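**Assumption:** the target is read as (5S,8R,9R,10S,13S)-8α-formyloxylabdan-15-oic acid; labdane numbering is used in all names, and every compound carries the decalin configuration of (+)-sclareolide. (+)-Sclareolide, cis-2-butene and (−)-Ipc2BOMe are bought.

## Retrosynthetic overview

1. The C8 formate goes on last: formylation of the tertiary alcohol of a benzyl ester, then hydrogenolysis.
2. The C15 acid comes from a terminal alkene (hydroboration, then oxidation); the C12 oxygen left by the coupling is removed by Barton–McCombie deoxygenation.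
3. Key C12–C13 bond: Brown (Z)-crotylboration of the C12 aldehyde 6 (fragment 1) with the C4 unit of cis-2-butene (fragment 2); this sets C13.
4. Aldehyde 6 comes from (+)-sclareolide by lactone reduction and O-protection.
5. No ring is built: rings A and B, with C5, C8, C9 and C10, come intact from sclareolide; only its lactone ring is opened (step 1).

## Route

Step 1
Reactants: 1 (+)-sclareolide
Product: 2 13,14,15,16-tetranorlabdane-8α,12-diol (ambradiol)
Conditions: LiAlH4, THF, 0 °C to rt; then Na2SO4·10H2O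
Reagents that add atoms: none
Why: Hydride reduction of the γ-lactone to the 1,4-diol is exhaustive and touches none of the four ring stereocentres, which are carried unchanged to the target.

Step 2
Reactants: 2 13,14,15,16-tetranorlabdane-8α,12-diol
Product: 3 8α-hydroxy-13,14,15,16-tetranorlabdan-12-yl acetate
Conditions: Ac2O (1.2 equiv), pyridine, CH2Cl2, 0 °C to rt
Reagents that add atoms: acetic anhydride, CC(=O)OC(C)=O
Why: Acylation (nucleophilic acyl substitution) takes only the primary hydroxyl because the hindered tertiary C8 hydroxyl does not react with Ac2O/pyridine at room temperature.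

Step 3
Reactants: 3 8α-hydroxy-13,14,15,16-tetranorlabdan-12-yl acetate
Product: 4 8α-(triethylsilyloxy)-13,14,15,16-tetranorlabdan-12-yl acetate
Conditions: TESOTf, 2,6-lutidine, CH2Cl2, −78 to 0 °C
Reagents that add atoms: triethylsilyl trifluoromethanesulfonate, CC[Si](CC)(CC)OS(=O)(=O)C(F)(F)F
Why: Silyl triflate/lutidine silylation is the standard way to cap a hindered tertiary alcohol, and the TES ether survives the basic, oxidative and radical steps up to step 11.

Step 4
Reactants: 4 8α-(triethylsilyloxy)-13,14,15,16-tetranorlabdan-12-yl acetate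
Product: 5 8α-(triethylsilyloxy)-13,14,15,16-tetranorlabdan-12-ol
Conditions: K2CO3 (0.2 equiv), MeOH, rt
Reagents that add atoms: none
Why: Base-catalysed transesterification (methanolysis) removes the acetate while the hindered tertiary TES ether is inert to K2CO3/MeOH.

Step 5
Reactants: 5 8α-(triethylsilyloxy)-13,14,15,16-tetranorlabdan-12-ol
Product: 6 8α-(triethylsilyloxy)-13,14,15,16-tetranorlabdan-12-al
Conditions: Dess–Martin periodinane, pyridine, CH2Cl2, 0 °C to rt
Reagents that add atoms: none
Why: Dess–Martin oxidation stops at the aldehyde, which cannot close to a lactol because O8 is silylated and which has no α-stereocentre to epimerise.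

Step 6
Reactants: 6 8α-(triethylsilyloxy)-13,14,15,16-tetranorlabdan-12-al; 7 cis-2-butene
Product: 12 (12R,13R)-8α-(triethylsilyloxy)labd-14-en-12-ol, via (Z)-crotylpotassium 8 (not isolated), via potassium crotylborate complex 9 (not isolated), via (Z)-crotyldiisopinocampheylborane 10 (not isolated), via borinate ester 11 (not isolated)
Conditions: 7, n-BuLi, KOt-Bu, THF, −78 to −45 °C; (−)-Ipc2BOMe [from (+)-α-pinene], −78 °C; BF3·OEt2, −78 °C; 6, −78 °C, 4 h; then 3 M NaOH, 30% H2O2, 0 °C to rt
Reagents that add atoms: none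
Why: Brown asymmetric crotylboration (carbonyl allylation) joins fragment 1 (aldehyde 6) and fragment 2 (the crotyl unit) through a closed chair transition state in which the Z geometry enforces the syn C12/C13 relationship and the isopinocampheyl groups from (+)-α-pinene direct attack to the Si face of the aldehyde, so C13 is set with the methyl orientation that becomes 13S in the target (expected about 95:5, minor diastereomer removed by chromatography; the C12 carbinol centre is erased in step 10).

Step 7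
Reactants: 12 (12R,13R)-8α-(triethylsilyloxy)labd-14-en-12-ol
Product: 14 (12R,13R)-8α-(triethylsilyloxy)labdane-12,15-diol, via B-alkyl-9-BBN adduct 13 (not isolated)
Conditions: 9-BBN (3 equiv), THF, 0 °C to rt; then 3 M NaOH, 30% H2O2, 0 °C to rt
Reagents that add atoms: hydrogen peroxide, OO
Why: Hydroboration–oxidation with bulky 9-BBN is anti-Markovnikov on the monosubstituted alkene and places oxygen on C15 without touching C13; removing the alkene before the radical step also excludes a homoallyl radical rearrangement.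

Step 8
Reactants: 14 (12R,13R)-8α-(triethylsilyloxy)labdane-12,15-diol
Product: 15 (12R,13R)-15-(tert-butyldimethylsilyloxy)-8α-(triethylsilyloxy)labdan-12-ol
Conditions: TBSCl (1.1 equiv), imidazole, CH2Cl2, 0 °C
Reagents that add atoms: tert-butyldimethylsilyl chloride, CC(C)(C)[Si](C)(C)Cl
Why: Silylation with TBSCl/imidazole is strongly selective for the primary over the hindered secondary hydroxyl.

Step 9
Reactants: 15 (12R,13R)-15-(tert-butyldimethylsilyloxy)-8α-(triethylsilyloxy)labdan-12-ol
Product: 16 O-[(12R,13R)-15-(tert-butyldimethylsilyloxy)-8α-(triethylsilyloxy)labdan-12-yl] O-phenyl thionocarbonate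
Conditions: PhOC(S)Cl, pyridine, DMAP (cat.), CH2Cl2, 0 °C to rt
Reagents that add atoms: O-phenyl chlorothionoformate, S=C(Cl)Oc1ccccc1
Why: DMAP-catalysed thioacylation of the only free hydroxyl gives the radical precursor for the Barton–McCombie deoxygenation.

Step 10
Reactants: 16 O-phenyl thionocarbonate of the C12 alcohol
Product: 17 (13S)-15-(tert-butyldimethylsilyloxy)-8α-(triethylsilyloxy)labdane
Conditions: Bu3SnH, AIBN (cat.), toluene, 100 °C
Reagents that add atoms: none
Why: Barton–McCombie radical deoxygenation removes the C12 oxygen through a secondary alkyl radical that is quenched by the stannane, and C13 is not involved, so its configuration is kept.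

Step 11
Reactants: 17 (13S)-15-(tert-butyldimethylsilyloxy)-8α-(triethylsilyloxy)labdane
Product: 18 (13S)-labdane-8α,15-diol
Conditions: HF·pyridine, pyridine/THF, 0 °C to rt
Reagents that add atoms: none
Why: Fluoride-driven desilylation removes both the primary TBS and the tertiary TES ether under buffered conditions that do not dehydrate the tertiary alcohol.

Step 12
Reactants: 18 (13S)-labdane-8α,15-diol
Product: 20 (13S)-8α-hydroxylabdan-15-oic acid, via hydroxy aldehyde 19 (not isolated)
Conditions: TEMPO (0.2 equiv), PhI(OAc)2 (2.5 equiv), MeCN/H2O 1:1, rt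
Reagents that add atoms: water, O
Why: Oxoammonium (TEMPO/PhI(OAc)2) oxidation takes the primary alcohol through the aldehyde hydrate to the acid and cannot oxidise the tertiary C8 alcohol.

Step 13
Reactants: 20 (13S)-8α-hydroxylabdan-15-oic acid
Product: 21 benzyl (13S)-8α-hydroxylabdan-15-oate
Conditions: BnBr, K2CO3, DMF, rt
Reagents that add atoms: benzyl bromide, BrCc1ccccc1
Why: SN2 O-alkylation of the carboxylate masks the acid so that the formylation cannot form a mixed anhydride, and the tertiary alcohol is not alkylated under these conditions.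

Step 14
Reactants: 21 benzyl (13S)-8α-hydroxylabdan-15-oate
Product: 22 benzyl (13S)-8α-formyloxylabdan-15-oate
Conditions: acetic formic anhydride (predistilled, 5 equiv), pyridine, DMAP (0.2 equiv), CH2Cl2, 0 °C to rt
Reagents that add atoms: acetic formic anhydride, CC(=O)OC=O
Why: Acyl transfer from the mixed anhydride occurs at the smaller, more electrophilic formyl carbon, which makes O-formylation feasible for the hindered tertiary hydroxyl, with retention at C8 because the C8–O bond is never broken.

Step 15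
Reactants: 22 benzyl (13S)-8α-formyloxylabdan-15-oate
Product: 23 (13S)-8α-formyloxylabdan-15-oic acid (target)
Conditions: H2 (1 atm), 10% Pd/C, EtOAc, rt
Reagents that add atoms: none
Why: Neutral hydrogenolysis of the benzyl ester frees the acid without hydrolysing the labile tertiary formate.

## Compound list

1 | (+)-sclareolide, (3aR,5aS,9aS,9bR)-3a,6,6,9a-tetramethyldecahydronaphtho[2,1-b]furan-2(1H)-one | O=C1C[C@@H]2[C@@]3(C)CCCC(C)(C)[C@@H]3CC[C@@]2(C)O1 | starting material
2 | 13,14,15,16-tetranorlabdane-8α,12-diol, (1R,2R,4aS,8aS)-1-(2-hydroxyethyl)-2,5,5,8a-tetramethyldecahydronaphthalen-2-ol | OCC[C@@H]1[C@@]2(C)CCCC(C)(C)[C@@H]2CC[C@@]1(C)O | intermediate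
3 | 8α-hydroxy-13,14,15,16-tetranorlabdan-12-yl acetate (primary acetate, free tertiary alcohol) | CC(=O)OCC[C@@H]1[C@@]2(C)CCCC(C)(C)[C@@H]2CC[C@@]1(C)O | intermediate
4 | 8α-(triethylsilyloxy)-13,14,15,16-tetranorlabdan-12-yl acetate | CC(=O)OCC[C@@H]1[C@@]2(C)CCCC(C)(C)[C@@H]2CC[C@@]1(C)O[Si](CC)(CC)CC | intermediate
5 | 8α-(triethylsilyloxy)-13,14,15,16-tetranorlabdan-12-ol | OCC[C@@H]1[C@@]2(C)CCCC(C)(C)[C@@H]2CC[C@@]1(C)O[Si](CC)(CC)CC | intermediate
6 | 8α-(triethylsilyloxy)-13,14,15,16-tetranorlabdan-12-al | O=CC[C@@H]1[C@@]2(C)CCCC(C)(C)[C@@H]2CC[C@@]1(C)O[Si](CC)(CC)CC | intermediate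
7 | cis-2-butene | C/C=C\C | starting material
8 | (Z)-crotylpotassium | C/C=C\C[K] | intermediate (not isolated)
9 | potassium (Z)-crotyl(methoxy)bis(isopinocampheyl)borate, isopinocampheyl groups from (+)-α-pinene | [K+].CO[B-](C/C=C\C)([C@@H]1C[C@@H]2C[C@H]([C@H]1C)C2(C)C)[C@@H]1C[C@@H]2C[C@H]([C@H]1C)C2(C)C | intermediate (not isolated)
10 | (Z)-crotyldiisopinocampheylborane | C/C=C\CB([C@@H]1C[C@@H]2C[C@H]([C@H]1C)C2(C)C)[C@@H]1C[C@@H]2C[C@H]([C@H]1C)C2(C)C | intermediate (not isolated)
11 | (12R,13R)-12-[bis(isopinocampheyl)boryloxy]-8α-(triethylsilyloxy)labd-14-ene (borinate ester) | C=C[C@@H](C)[C@H](OB([C@@H]1C[C@@H]2C[C@H]([C@H]1C)C2(C)C)[C@@H]1C[C@@H]2C[C@H]([C@H]1C)C2(C)C)C[C@@H]1[C@@]2(C)CCCC(C)(C)[C@@H]2CC[C@@]1(C)O[Si](CC)(CC)CC | intermediate (not isolated)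
12 | (12R,13R)-8α-(triethylsilyloxy)labd-14-en-12-ol (syn homoallylic alcohol) | C=C[C@@H](C)[C@H](O)C[C@@H]1[C@@]2(C)CCCC(C)(C)[C@@H]2CC[C@@]1(C)O[Si](CC)(CC)CC | intermediate
13 | (12R,13R)-15-(9-borabicyclo[3.3.1]nonan-9-yl)-8α-(triethylsilyloxy)labdan-12-ol | C1CC2CCCC(C1)B2CC[C@@H](C)[C@H](O)C[C@@H]1[C@@]2(C)CCCC(C)(C)[C@@H]2CC[C@@]1(C)O[Si](CC)(CC)CC | intermediate (not isolated)
14 | (12R,13R)-8α-(triethylsilyloxy)labdane-12,15-diol | OCC[C@@H](C)[C@H](O)C[C@@H]1[C@@]2(C)CCCC(C)(C)[C@@H]2CC[C@@]1(C)O[Si](CC)(CC)CC | intermediate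
15 | (12R,13R)-15-(tert-butyldimethylsilyloxy)-8α-(triethylsilyloxy)labdan-12-ol | CC(C)(C)[Si](C)(C)OCC[C@@H](C)[C@H](O)C[C@@H]1[C@@]2(C)CCCC(C)(C)[C@@H]2CC[C@@]1(C)O[Si](CC)(CC)CC | intermediate
16 | O-[(12R,13R)-15-(tert-butyldimethylsilyloxy)-8α-(triethylsilyloxy)labdan-12-yl] O-phenyl thionocarbonate | CC(C)(C)[Si](C)(C)OCC[C@@H](C)[C@H](OC(=S)Oc1ccccc1)C[C@@H]1[C@@]2(C)CCCC(C)(C)[C@@H]2CC[C@@]1(C)O[Si](CC)(CC)CC | intermediate
17 | (13S)-15-(tert-butyldimethylsilyloxy)-8α-(triethylsilyloxy)labdane | C[C@@H](CC[C@@H]1[C@@]2(C)CCCC(C)(C)[C@@H]2CC[C@@]1(C)O[Si](CC)(CC)CC)CCO[Si](C)(C)C(C)(C)C | intermediate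
18 | (13S)-labdane-8α,15-diol | C[C@@H](CC[C@@H]1[C@@]2(C)CCCC(C)(C)[C@@H]2CC[C@@]1(C)O)CCO | intermediate
19 | (13S)-8α-hydroxylabdan-15-al | C[C@@H](CC[C@@H]1[C@@]2(C)CCCC(C)(C)[C@@H]2CC[C@@]1(C)O)CC=O | intermediate (not isolated)
20 | (13S)-8α-hydroxylabdan-15-oic acid | C[C@@H](CC[C@@H]1[C@@]2(C)CCCC(C)(C)[C@@H]2CC[C@@]1(C)O)CC(=O)O | intermediate
21 | benzyl (13S)-8α-hydroxylabdan-15-oate | C[C@@H](CC[C@@H]1[C@@]2(C)CCCC(C)(C)[C@@H]2CC[C@@]1(C)O)CC(=O)OCc1ccccc1 | intermediate
22 | benzyl (13S)-8α-formyloxylabdan-15-oate | C[C@@H](CC[C@@H]1[C@@]2(C)CCCC(C)(C)[C@@H]2CC[C@@]1(C)OC=O)CC(=O)OCc1ccccc1 | intermediate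
23 | (13S)-8α-formyloxylabdan-15-oic acid, (5S,8R,9R,10S,13S) | C[C@@H](CC[C@@H]1[C@@]2(C)CCCC(C)(C)[C@@H]2CC[C@@]1(C)OC=O)CC(=O)O | target

## Summary

Total step count: 15. Longest linear sequence: 15 steps (1 to 23).

**Three steps most likely to fail**

Step 6 (Brown crotylboration). The reagent must be kept at −78 °C to hold its Z geometry, and the facial selectivity on this β-branched aldehyde fixes C13. The fallback sets out from 5 and comes back at 20. Alcohol 5 is converted with I2, PPh3 and imidazole into the primary iodide F1. Mg in THF turns this into the Grignard reagent F2. With CuBr·SMe2 in THF/Me2S at −40 °C, F2 adds in a conjugate (Michael-type) sense to (S)-3-[(E)-but-2-enoyl]-4-phenyloxazolidin-2-one, itself made from (S)-4-phenyloxazolidin-2-one and crotonyl chloride. The chelated s-cis imide is attacked on the face away from the phenyl group, which gives the 13S imide F3. LiOH/H2O2 removes the auxiliary to give the silyl-protected acid F4, and HF·pyridine then frees the C8 hydroxyl to give 20. This replaces reagent-controlled allylation by auxiliary-controlled conjugate addition, never introduces the C12 oxygen, and makes steps 7 to 12 unnecessary.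

Step 10 (Barton–McCombie deoxygenation). The hindered secondary thionocarbonate may give a short radical chain or return the alcohol. The fallback sets out from 15 and comes back at 17. Dess–Martin oxidation of 15 gives the ketone F5. Condensation with TsNHNH2 in EtOH at rt gives the tosylhydrazone F6. Catecholborane in CHCl3 at 0 °C, followed by NaOAc·3H2O at reflux, reduces this to the methylene compound 17. This is a polar hydride route through the carbonyl instead of a radical route; its own risk is epimerisation at C13 next to the ketone, so F5 is carried on at once under near-neutral conditions.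

Step 14 (formylation of the hindered tertiary alcohol). Conversion may be incomplete or acetate may compete. The fallback sets out from 18 and comes back at 23. Diol 18 is held in neat acetic formic anhydride with pyridine at 40 °C until both hydroxyls are esterified, giving the bis-formate F7. KHCO3 in MeOH at 0 °C removes only the unhindered primary formate and gives the 8-formyloxy alcohol F8. Dess–Martin oxidation gives the formyloxy aldehyde F9, and Pinnick oxidation (NaClO2, NaH2PO4, 2-methyl-2-butene, t-BuOH/H2O) gives 23 directly. The formate is thus installed under forcing conditions on a substrate with no ester to protect, and the benzyl ester steps are dropped. The C8 formylation itself is still an acyl transfer, so this fallback helps only if the problem in step 14 is rate or selectivity and not an intrinsic failure of that hydroxyl to react.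

## Further compounds

F1 | step 6 | 12-iodo-8α-(triethylsilyloxy)-13,14,15,16-tetranorlabdane | ICC[C@@H]1[C@@]2(C)CCCC(C)(C)[C@@H]2CC[C@@]1(C)O[Si](CC)(CC)CC
F2 | step 6 | [8α-(triethylsilyloxy)-13,14,15,16-tetranorlabdan-12-yl]magnesium iodide | I[Mg]CC[C@@H]1[C@@]2(C)CCCC(C)(C)[C@@H]2CC[C@@]1(C)O[Si](CC)(CC)CC
F3 | step 6 | (S)-4-phenyl-3-[(13S)-8α-(triethylsilyloxy)labdan-15-oyl]oxazolidin-2-one | C[C@@H](CC[C@@H]1[C@@]2(C)CCCC(C)(C)[C@@H]2CC[C@@]1(C)O[Si](CC)(CC)CC)CC(=O)N1[C@@H](c2ccccc2)COC1=O
F4 | step 6 | (13S)-8α-(triethylsilyloxy)labdan-15-oic acid | C[C@@H](CC[C@@H]1[C@@]2(C)CCCC(C)(C)[C@@H]2CC[C@@]1(C)O[Si](CC)(CC)CC)CC(=O)O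
F5 | step 10 | (13R)-15-(tert-butyldimethylsilyloxy)-8α-(triethylsilyloxy)labdan-12-one | CC(C)(C)[Si](C)(C)OCC[C@@H](C)C(=O)C[C@@H]1[C@@]2(C)CCCC(C)(C)[C@@H]2CC[C@@]1(C)O[Si](CC)(CC)CC
F6 | step 10 | (13R)-15-(tert-butyldimethylsilyloxy)-8α-(triethylsilyloxy)labdan-12-one tosylhydrazone | CC(C)(C)[Si](C)(C)OCC[C@@H](C)C(=NNS(=O)(=O)c1ccc(C)cc1)C[C@@H]1[C@@]2(C)CCCC(C)(C)[C@@H]2CC[C@@]1(C)O[Si](CC)(CC)CC
F7 | step 14 | (13S)-labdane-8α,15-diyl diformate | C[C@@H](CC[C@@H]1[C@@]2(C)CCCC(C)(C)[C@@H]2CC[C@@]1(C)OC=O)CCOC=O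
F8 | step 14 | (13S)-8α-formyloxylabdan-15-ol | C[C@@H](CC[C@@H]1[C@@]2(C)CCCC(C)(C)[C@@H]2CC[C@@]1(C)OC=O)CCO
F9 | step 14 | (13S)-8α-formyloxylabdan-15-al | C[C@@H](CC[C@@H]1[C@@]2(C)CCCC(C)(C)[C@@H]2CC[C@@]1(C)OC=O)CC=O
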